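The earlier runs and the new flask are calculated with constants of no real substance; scatter was added.

Over 30 h in a closed, isothermal flask, starting material meets reagent, and we want to know where the charge ends up.

in all of them: starting material 0.050 M

|  | reagent | protic impurity | remark | time |
|---|---|---|---|---|
| green | 0.030 M | 1 mM | run made earlier |  |
| amber | 0.045 M | 1 mM | run made earlier |  |
| flask | 0.0600 M | 1.00 mM |  | 30 h |

- green (time / h: starting material / %, adduct / %, product / %): 1.33: 97.2, 2.0, 0.1; 4.00: 95.1, 1.3, 4.3; 6.00: 92.8, 1.2, 2.3; 10.0: 92.6, 1.0, 2.0; 15.0: 93.1, 0.2, 7.2; 20.0: 89.7, 0.2, 6.5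
- amber (time / h: starting material / %, adduct / %, product / %): 1.33: 95.9, 3.3, 0.5; 4.00: 93.7, 2.3, 1.2; 6.00: 92.5, 3.1, 3.8; 10.0: 89.3, 1.1, 5.9; 15.0: 87.1, 3.9, 8.1; 20.0: 86.0, 1.2, 9.0

(scatter of a reading: 1 percentage point)

1. the species in which most of what was charged as starting material, at 30 h sits (starting material / adduct / product)
2. the largest share itself, whichever of these holds it, in percent of the starting material charged

- steps thought possible: starting material + protic impurity -> quenched substrate; adduct -> product; starting material + reagent <-> adduct

We reckon with the fraction left, not the fraction made. We count the protic impurity as having reacted with its equal amount of starting material, 2.00% of the charge, which leaves a pool of 98.0%. Starting material and adduct both stay in that pool, and product leaves it. If the pool decays like a first-order lag whose rate scales with reagent (pseudo-first-order), one number describes it: the loss constant, minus the logarithm of the fraction of the pool left, divided by reagent charge times time.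

| run | at 15.0 h | at 20.0 h |
|---|---|---|
| green | 0.109 L mol⁻¹ h⁻¹ | 0.144 L mol⁻¹ h⁻¹ |
| amber | 0.110 L mol⁻¹ h⁻¹ | 0.130 L mol⁻¹ h⁻¹ |

The last readings give 0.137 L mol⁻¹ h⁻¹, and so a pool of 76.6% in the flask. That is the weak link: a scatter of 1 percentage point sits on a loss of just 8.1 points in green. All four values together give 0.123 L mol⁻¹ h⁻¹, lower. The time constant at the flask's charge is then 135 h, and the pool at 30 h is 78.5%. Amber's adduct averages 2.48%. Scaled to the flask's reagent, that is 3.31%, so we commit to 75.2% starting material.

The forecast says starting material at 77%, holding that “Product forms slowly”.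

The flask gives starting material at 76.5%.

    starting material + protic impurity → quenched substrate (k = 36.2 L mol⁻¹ min⁻¹)
    adduct → product (k = 0.00319 min⁻¹)
    starting material + reagent ⇌ adduct (K = 0.741 L mol⁻¹, k = 0.104 L mol⁻¹ min⁻¹)

With 2.73% adduct, the pool in the flask stands at 79.2%, which returns a loss constant of 0.118 L mol⁻¹ h⁻¹. Now take the neighbouring flask, the same flask but with 0.24 M of reagent. Our constant puts its pool at 40.4% after 30 h. That flask holds 38.6% starting material and 5.90% adduct, a pool of 44.5%, with product now the largest share at 53.5%. Its own loss constant comes out at 0.110 L mol⁻¹ h⁻¹.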